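## Retrosynthetic overview

- The target is a (2S)-7-hydroxyflavanone. The free 7-OH comes from a triisopropylsilyl ether, and the two ring B side chains come from a 3'-iodo/5'-bromo pair: Heck coupling at C–I, then Stille prenylation at C–Br.
- The strategy rests on C2 of ring C: it is benzylic to ring B and bound to O1, so it is the CH2 carbon of an O1–CH2–aryl ether. The C2–C3 bond is made by insertion of a C3 carbene, from a terminal diazoketone, into one C2–H bond under a chiral dirhodium catalyst.
- The diazoketone comes from the benzoic acid (acyl chloride, diazomethane), the acid from the aldehyde (Pinnick), and the aldehyde from Mitsunobu etherification of 4-O-silylated 2,4-dihydroxybenzaldehyde with the bromo-iodo-methoxybenzyl alcohol.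
- Rings A and B are bought as the two aromatic aldehydes; ring C is the only ring formed, and it is closed in the key step.

Key step: step 8

Remark on the chemistry: the sense of induction of Rh2(PTTL)4 for this substrate cannot be predicted with confidence. The route uses the enantiomer of this catalyst that delivers the 2S product, to be settled on the first small-scale run.

## Route

Step 1
Reactants: 1 3-bromo-4-hydroxybenzaldehyde
Product: 2 3-bromo-4-hydroxy-5-iodobenzaldehyde
Conditions: N-iodosuccinimide, AcOH, rt
Reagents that add atoms: N-iodosuccinimide, O=C1CCC(=O)N1I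
Why: Electrophilic aromatic iodination; the phenol directs to its only free ortho position, the other ortho and the para positions being blocked.

Step 2
Reactants: 2 3-bromo-4-hydroxy-5-iodobenzaldehyde
Product: 3 3-bromo-5-iodo-4-methoxybenzaldehyde
Conditions: MeI, K2CO3, DMF, rt
Reagents that add atoms: iodomethane, CI
Why: Williamson O-methylation of the acidic, doubly ortho-halogenated phenol with a small electrophile.

Step 3
Reactants: 3 3-bromo-5-iodo-4-methoxybenzaldehyde
Product: 4 (3-bromo-5-iodo-4-methoxyphenyl)methanol
Conditions: NaBH4, MeOH/THF, 0 °C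
Reagents that add atoms: none
Why: Hydride reduction of the aldehyde; the aryl halides and the methyl ether are inert to NaBH4.

Step 4
Reactants: 5 2,4-dihydroxybenzaldehyde
Product: 6 2-hydroxy-4-(triisopropylsilyloxy)benzaldehyde
Conditions: TIPSCl (1.05 equiv), imidazole, CH2Cl2, 0 °C to rt
Reagents that add atoms: triisopropylsilyl chloride, CC(C)[Si](Cl)(C(C)C)C(C)C
Why: Selective silylation; the 4-OH is free and more acidic, whereas the 2-OH is tied up in a hydrogen bond to the formyl group, so one equivalent of the bulky chloride should react at O4 only.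

Step 5
Reactants: 6 2-hydroxy-4-(triisopropylsilyloxy)benzaldehyde; 4 (3-bromo-5-iodo-4-methoxyphenyl)methanol
Product: 7 2-[(3-bromo-5-iodo-4-methoxyphenyl)methoxy]-4-(triisopropylsilyloxy)benzaldehyde
Conditions: PPh3, DIAD, THF, 0 °C to rt
Reagents that add atoms: none
Why: Mitsunobu etherification; the primary benzylic alcohol is activated as its alkoxyphosphonium salt and displaced (SN2) by the salicylaldehyde-type phenol under neutral conditions, which spares the base-labile aryl silyl ether that a carbonate-mediated benzylation would endanger.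

Step 6
Reactants: 7 2-[(3-bromo-5-iodo-4-methoxyphenyl)methoxy]-4-(triisopropylsilyloxy)benzaldehyde
Product: 8 2-[(3-bromo-5-iodo-4-methoxyphenyl)methoxy]-4-(triisopropylsilyloxy)benzoic acid
Conditions: NaClO2, NaH2PO4, 2-methylbut-2-ene, t-BuOH/THF/H2O, rt
Reagents that add atoms: sodium chlorite, [Na+].[O-]Cl=O
Why: Pinnick oxidation under buffered, mildly acidic conditions; the alkene scavenges HOCl so that electron-rich ring A is not chlorinated, and the silyl ether, benzyl ether and halides are untouched.

Step 7
Reactants: 8 2-[(3-bromo-5-iodo-4-methoxyphenyl)methoxy]-4-(triisopropylsilyloxy)benzoic acid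
Product: 10 1-{2-[(3-bromo-5-iodo-4-methoxyphenyl)methoxy]-4-(triisopropylsilyloxy)phenyl}-2-diazoethanone, via acyl chloride 9 (not isolated)
Conditions: (COCl)2, cat. DMF, CH2Cl2, 0 °C to rt; evaporate; CH2N2 (3 equiv), Et2O, 0 °C
Reagents that add atoms: diazomethane, C=[N+]=[N-]; oxalyl chloride, ClC(=O)C(Cl)=O (chlorine of intermediate 9 only)
Why: Acylation of diazomethane by the acyl chloride (first stage of an Arndt–Eistert sequence) gives the terminal diazoketone more reliably for an electron-rich aroyl group than a mixed anhydride would; excess diazomethane consumes the HCl so that no chloromethyl ketone forms.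

Step 8
Reactants: 10 1-{2-[(3-bromo-5-iodo-4-methoxyphenyl)methoxy]-4-(triisopropylsilyloxy)phenyl}-2-diazoethanone
Product: 11 (2S)-2-(3-bromo-5-iodo-4-methoxyphenyl)-7-(triisopropylsilyloxy)chroman-4-one
Conditions: the appropriate enantiomer of Rh2(PTTL)4 [dirhodium tetrakis(N-phthaloyl-tert-leucinate)] (2 mol %), 4 Å MS, CH2Cl2, 0 °C, slow addition of 10
Reagents that add atoms: none
Why: The divalent rhodium catalyst should expel N2 from 10 to give an electrophilic acyl carbene at C3, which inserts into one of the two enantiotopic O1–CH2–aryl hydrogens through a concerted, asynchronous three-centre transition state with hydride-transfer character, forming the C2–C3 bond. The closest known reaction type is the dirhodium-carboxylate-catalysed intramolecular C–H insertion of 2-alkoxyaryl diazoketones to chroman-4-ones. Ring C is closed as a six-membered ring by a 1,6-insertion (C3, C4, C4a, C8a, O1, C2); ring A holds carbene and ether within reach, and no 1,5 C–H bond exists as an alternative. The C2 stereocentre is set by the chiral phthalimido-tert-leucinate ligand shell, which tells the two enantiotopic hydrogens apart; the sense is checked on the first run. The step needs insertion to win over carbene attack on the O1 lone pair (oxonium ylide, then 1,2-benzyl shift to a 2-benzylbenzofuran-3-one): the C–H bond is activated by both O1 and ring B, O1 is a weakened donor because it is conjugated to the C4 carbonyl through ring A, the para silyloxy group tempers the carbene, and ylide formation on rhodium is reversible while insertion is not. Ring B carries no alkene at this stage, and slow addition at low temperature suppresses carbene dimerisation.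

Step 9
Reactants: 11 (2S)-2-(3-bromo-5-iodo-4-methoxyphenyl)-7-(triisopropylsilyloxy)chroman-4-one; 12 2-methylbut-3-en-2-ol
Product: 13 (2S)-2-{3-bromo-5-[(E)-3-hydroxy-3-methylbut-1-enyl]-4-methoxyphenyl}-7-(triisopropylsilyloxy)chroman-4-one
Conditions: Pd(OAc)2 (5 mol %), n-Bu4NCl, NaHCO3, DMF, 50 °C
Reagents that add atoms: none
Why: Heck reaction under ligand-free phase-transfer conditions; oxidative addition of zerovalent palladium is much faster at C–I than at C–Br, syn-insertion and syn-β-hydride elimination give the E-alkene, the tertiary carbinol has no hydrogen that could divert the product to a ketone, and the weak base at 50 °C should leave C2 alone.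

Step 10
Reactants: 13 (2S)-2-{3-bromo-5-[(E)-3-hydroxy-3-methylbut-1-enyl]-4-methoxyphenyl}-7-(triisopropylsilyloxy)chroman-4-one; 14 tributyl(3-methylbut-2-enyl)stannane
Product: 15 (2S)-2-{3-[(E)-3-hydroxy-3-methylbut-1-enyl]-4-methoxy-5-(3-methylbut-2-enyl)phenyl}-7-(triisopropylsilyloxy)chroman-4-one
Conditions: Pd(PPh3)4 (10 mol %), degassed DMF, 90 °C
Reagents that add atoms: none
Why: Stille coupling of the remaining aryl bromide with the prenylstannane under neutral conditions; reductive elimination at the less hindered terminus should give the linear prenyl group, and the ketone, free tertiary alcohol and silyl ether are tolerated.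

Step 11
Reactants: 15 (2S)-2-{3-[(E)-3-hydroxy-3-methylbut-1-enyl]-4-methoxy-5-(3-methylbut-2-enyl)phenyl}-7-(triisopropylsilyloxy)chroman-4-one
Product: 16 (2S)-7-hydroxy-2-{3-[(E)-3-hydroxy-3-methylbut-1-enyl]-4-methoxy-5-(3-methylbut-2-enyl)phenyl}chroman-4-one
Conditions: TBAF, AcOH (1:1), THF, 0 °C
Reagents that add atoms: none
Why: Fluoride desilylation of the aryl silyl ether, whose phenoxide para to the carbonyl is a good leaving group; acetic acid buffering keeps the medium from turning basic, so C2 is protected from retro-oxa-Michael racemisation, and the tertiary allylic alcohol never meets strong acid.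

## Compound list

1 | 3-bromo-4-hydroxybenzaldehyde | O=Cc1ccc(O)c(Br)c1 | starting material
2 | 3-bromo-4-hydroxy-5-iodobenzaldehyde | O=Cc1cc(Br)c(O)c(I)c1 | intermediate
3 | 3-bromo-5-iodo-4-methoxybenzaldehyde | COc1c(Br)cc(C=O)cc1I | intermediate
4 | (3-bromo-5-iodo-4-methoxyphenyl)methanol | COc1c(Br)cc(CO)cc1I | intermediate
5 | 2,4-dihydroxybenzaldehyde | O=Cc1ccc(O)cc1O | starting material
6 | 2-hydroxy-4-(triisopropylsilyloxy)benzaldehyde | O=Cc1ccc(O[Si](C(C)C)(C(C)C)C(C)C)cc1O | intermediate
7 | 2-[(3-bromo-5-iodo-4-methoxyphenyl)methoxy]-4-(triisopropylsilyloxy)benzaldehyde | O=Cc1ccc(O[Si](C(C)C)(C(C)C)C(C)C)cc1OCc1cc(Br)c(OC)c(I)c1 | intermediate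
8 | 2-[(3-bromo-5-iodo-4-methoxyphenyl)methoxy]-4-(triisopropylsilyloxy)benzoic acid | OC(=O)c1ccc(O[Si](C(C)C)(C(C)C)C(C)C)cc1OCc1cc(Br)c(OC)c(I)c1 | intermediate
9 | 2-[(3-bromo-5-iodo-4-methoxyphenyl)methoxy]-4-(triisopropylsilyloxy)benzoyl chloride | ClC(=O)c1ccc(O[Si](C(C)C)(C(C)C)C(C)C)cc1OCc1cc(Br)c(OC)c(I)c1 | intermediate
10 | 1-{2-[(3-bromo-5-iodo-4-methoxyphenyl)methoxy]-4-(triisopropylsilyloxy)phenyl}-2-diazoethanone | [N-]=[N+]=CC(=O)c1ccc(O[Si](C(C)C)(C(C)C)C(C)C)cc1OCc1cc(Br)c(OC)c(I)c1 | intermediate
11 | (2S)-2-(3-bromo-5-iodo-4-methoxyphenyl)-7-(triisopropylsilyloxy)chroman-4-one | COc1c(I)cc([C@@H]2CC(=O)c3ccc(O[Si](C(C)C)(C(C)C)C(C)C)cc3O2)cc1Br | intermediate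
12 | 2-methylbut-3-en-2-ol | C=CC(C)(C)O | starting material
13 | (2S)-2-{3-bromo-5-[(E)-3-hydroxy-3-methylbut-1-enyl]-4-methoxyphenyl}-7-(triisopropylsilyloxy)chroman-4-one | COc1c(/C=C/C(C)(C)O)cc([C@@H]2CC(=O)c3ccc(O[Si](C(C)C)(C(C)C)C(C)C)cc3O2)cc1Br | intermediate
14 | tributyl(3-methylbut-2-enyl)stannane | CCCC[Sn](CCCC)(CCCC)CC=C(C)C | starting material
15 | (2S)-2-{3-[(E)-3-hydroxy-3-methylbut-1-enyl]-4-methoxy-5-(3-methylbut-2-enyl)phenyl}-7-(triisopropylsilyloxy)chroman-4-one | COc1c(/C=C/C(C)(C)O)cc([C@@H]2CC(=O)c3ccc(O[Si](C(C)C)(C(C)C)C(C)C)cc3O2)cc1CC=C(C)C | intermediate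
16 | (2S)-7-hydroxy-2-{3-[(E)-3-hydroxy-3-methylbut-1-enyl]-4-methoxy-5-(3-methylbut-2-enyl)phenyl}chroman-4-one | COc1c(/C=C/C(C)(C)O)cc([C@@H]2CC(=O)c3ccc(O)cc3O2)cc1CC=C(C)C | target

## Step count and risks

Total step count: 11. Longest linear sequence: 10 steps (steps 1–3 and 5–11, from compound 1).

Steps most likely to fail:

1. Step 8 (carbene C–H insertion). The carbene may attack the O1 lone pair and undergo a 1,2-benzyl shift instead of inserting. The benzylic C–H bond, deactivated by the two meta halogens, may react too slowly. The catalyst may discriminate poorly between the two enantiotopic hydrogens. Fallback, setting out from aldehyde 3 and returning at 11: Claisen–Schmidt condensation of 3 with commercial 1-(2,4-dihydroxyphenyl)ethanone (KOH, aqueous EtOH, rt) should give (E)-3-(3-bromo-5-iodo-4-methoxyphenyl)-1-(2,4-dihydroxyphenyl)prop-2-en-1-one F1. Oxa-Michael ring closure (NaOAc, EtOH, reflux) should give racemic 2-(3-bromo-5-iodo-4-methoxyphenyl)-7-hydroxychroman-4-one F2. Silylation (TIPSCl, imidazole, CH2Cl2) should give racemic 2-(3-bromo-5-iodo-4-methoxyphenyl)-7-(triisopropylsilyloxy)chroman-4-one F3. Preparative HPLC on a polysaccharide chiral stationary phase then delivers 11; the 2R enantiomer can be re-equilibrated through the chalcone with base and recycled.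

2. Step 10 (Stille prenylation). Coupling through the γ-carbon of the prenyl unit (reverse prenylation), sluggish oxidative addition into the hindered, electron-rich C–Br bond, and palladium hydride-mediated alkene migration at 90 °C are the failure processes. Fallback, setting out from 13 and returning at 15: Stille coupling of 13 with allyltributylstannane (Pd(PPh3)4, DMF, 80 °C), which has no α/γ ambiguity, should give (2S)-2-{3-allyl-5-[(E)-3-hydroxy-3-methylbut-1-enyl]-4-methoxyphenyl}-7-(triisopropylsilyloxy)chroman-4-one F4. Cross-metathesis of the terminal alkene with excess 2-methylbut-2-ene (second-generation Grubbs catalyst, CH2Cl2, rt to 40 °C) should then give 15; the hindered styrenyl alkene next to the quaternary carbinol should not take part.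

3. Step 9 (Heck coupling). Base-induced enolisation and retro-oxa-Michael opening of ring C, eroding the C2 configuration in warm DMF, and competing oxidative addition at C–Br are the failure processes. Fallback, setting out from 11 and returning at 13: hydrostannylation of 2-methylbut-3-yn-2-ol (Bu3SnH, PdCl2(PPh3)2, THF, 0 °C) should give (E)-2-methyl-4-(tributylstannyl)but-3-en-2-ol F5. Base-free Stille coupling of F5 with 11 at the C–I bond (Pd(PPh3)4, CuI, DMF, rt to 40 °C) should give 13 with the E geometry fixed by the stannane.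

## Further compounds

F1 | step 8 | (E)-3-(3-bromo-5-iodo-4-methoxyphenyl)-1-(2,4-dihydroxyphenyl)prop-2-en-1-one | COc1c(Br)cc(/C=C/C(=O)c2ccc(O)cc2O)cc1I
F2 | step 8 | racemic 2-(3-bromo-5-iodo-4-methoxyphenyl)-7-hydroxychroman-4-one | COc1c(I)cc(C2CC(=O)c3ccc(O)cc3O2)cc1Br
F3 | step 8 | racemic 2-(3-bromo-5-iodo-4-methoxyphenyl)-7-(triisopropylsilyloxy)chroman-4-one | COc1c(I)cc(C2CC(=O)c3ccc(O[Si](C(C)C)(C(C)C)C(C)C)cc3O2)cc1Br
F4 | step 10 | (2S)-2-{3-allyl-5-[(E)-3-hydroxy-3-methylbut-1-enyl]-4-methoxyphenyl}-7-(triisopropylsilyloxy)chroman-4-one | COc1c(/C=C/C(C)(C)O)cc([C@@H]2CC(=O)c3ccc(O[Si](C(C)C)(C(C)C)C(C)C)cc3O2)cc1CC=C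
F5 | step 9 | (E)-2-methyl-4-(tributylstannyl)but-3-en-2-ol | CCCC[Sn](CCCC)(CCCC)/C=C/C(C)(C)O
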